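**Retrosynthetic overview**

1. The strategy rests on the furan ring of the benzofuran. Its O1–C2 bond and the hindered C3–C1′ biaryl bond lie on either side of C2=C3, which is read back as the triple bond of a 2-alkynylphenol. Both bonds are cut at once, giving alkynylresorcinol 14 and aryl iodide 7 (Cacchi-type arylative oxypalladation).
2. The furan is the only ring formed (step 10); both benzene rings are bought.
3. Alkynylresorcinol 14 comes from 3,5-dimethoxytoluene by ring iodination, O-demethylation, acetate masking, Sonogashira coupling with methyl pent-4-ynoate and mild methanolysis.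
4. In iodide 7 the iodine is meta to both oxygens, out of reach of electrophilic iodination. It is therefore placed by sterically controlled C–H borylation of 2,6-dimethoxytoluene and iododeboronation; the second C-methyl follows by formylation and silane reduction at one of two symmetry-equivalent positions.
5. End game: BBr3 frees the two remaining phenols (and cleaves the ester), and Fischer esterification restores the methyl ester.

Key step: step 10

Assumption: the C3–C1′ biaryl axis is hindered, but the target SMILES assigns it no configuration and the molecule has no stereocentre, so the route makes no attempt at axial control.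

**Route**

Step 1
Reactants: 1 2,6-dimethoxytoluene
Product: 2 2-(3,5-dimethoxy-4-methylphenyl)-4,4,5,5-tetramethyl-1,3,2-dioxaborolane
Conditions: B2pin2 (1.0 equiv), [Ir(OMe)(cod)]2 (1.5 mol %), 4,4′-di-tert-butyl-2,2′-bipyridine (3 mol %), THF, 80 °C
Reagents that add atoms: bis(pinacolato)diboron, CC1(C)OB(OC1(C)C)B1OC(C)(C)C(C)(C)O1
Why: Iridium-catalysed aromatic C–H borylation is governed by sterics, and C4–H of 1 is the only ring C–H without an ortho substituent, so boron should enter meta to both methoxy groups.

Step 2
Reactants: 2 2-(3,5-dimethoxy-4-methylphenyl)-4,4,5,5-tetramethyl-1,3,2-dioxaborolane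
Product: 3 5-iodo-1,3-dimethoxy-2-methylbenzene
Conditions: CuI (10 mol %), 1,10-phenanthroline (20 mol %), KI (1.5 equiv), MeOH/H2O 4:1, air, 80 °C
Reagents that add atoms: potassium iodide, [K+].[I-]
Why: Copper-mediated aerobic iododeboronation replaces boron by iodine at the ipso carbon through an arylcopper intermediate, so the halogen stays at the position chosen in step 1 and does not follow the ortho/para bias of the methoxy groups.

Step 3
Reactants: 3 5-iodo-1,3-dimethoxy-2-methylbenzene
Product: 5 6-iodo-2,4-dimethoxy-3-methylbenzaldehyde, via α-chloro ether 4 (not isolated)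
Conditions: Cl2CHOMe (1.5 equiv), TiCl4 (2.2 equiv), CH2Cl2, −10 → 0 °C; then ice-cold 1 M HCl
Reagents that add atoms: dichloromethyl methyl ether, COC(Cl)Cl; water (work-up, carbonyl oxygen), O
Why: Rieche formylation: the two open ring positions of 3 are equivalent by symmetry and each is ortho to one methoxy group and para to the other, so a single aldehyde should result after hydrolysis of the α-chloro ether, while the iodine, meta to both donors, is not prone to acid-induced loss.

Step 4
Reactants: 5 6-iodo-2,4-dimethoxy-3-methylbenzaldehyde
Product: 7 1-iodo-3,5-dimethoxy-2,4-dimethylbenzene, via benzylic alcohol 6 (not isolated)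
Conditions: Et3SiH (3 equiv), TFA, CH2Cl2, 0 °C → rt
Reagents that add atoms: none
Why: Ionic hydrogenation: hydride transfer to the protonated aldehyde gives the benzylic alcohol, whose cation is stabilised by the ortho and para methoxy groups and is reduced by a second equivalent of silane to the methyl group, with the aryl iodide inert to these conditions.

Step 5
Reactants: 8 3,5-dimethoxytoluene
Product: 9 2-iodo-1,5-dimethoxy-3-methylbenzene
Conditions: NIS (1.05 equiv), MeCN, rt, dark
Reagents that add atoms: N-iodosuccinimide, O=C1CCC(=O)N1I
Why: Electrophilic aromatic iodination of the orcinol dimethyl ether is expected at C2, para to one methoxy group and ortho to the other, in preference to the position flanked by both methoxy groups.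

Step 6
Reactants: 9 2-iodo-1,5-dimethoxy-3-methylbenzene
Product: 10 4-iodo-5-methylbenzene-1,3-diol
Conditions: BBr3 (3 equiv), CH2Cl2, −78 → 0 °C; ice-water quench
Reagents that add atoms: none
Why: BBr3 cleavage of aryl methyl ethers (boron coordination at oxygen, bromide attack on the methyl group) should free both phenols while the aryl iodide is kept by working cold and quenching promptly.

Step 7
Reactants: 10 4-iodo-5-methylbenzene-1,3-diol
Product: 11 4-iodo-5-methyl-1,3-phenylene diacetate
Conditions: Ac2O (2.5 equiv), pyridine, DMAP (cat.), CH2Cl2, 0 °C → rt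
Reagents that add atoms: acetic anhydride, CC(=O)OC(C)=O
Why: DMAP-catalysed O-acetylation masks the ortho hydroxyl so that it cannot close onto the alkyne under the palladium and copper of the next step.

Step 8
Reactants: 11 4-iodo-5-methyl-1,3-phenylene diacetate; 12 methyl pent-4-ynoate
Product: 13 methyl 5-[2,4-bis(acetyloxy)-6-methylphenyl]pent-4-ynoate
Conditions: PdCl2(PPh3)2 (3 mol %), CuI (5 mol %), Et3N (3 equiv), degassed THF, 50 °C
Reagents that add atoms: none
Why: Sonogashira coupling of an aryl iodide with a terminal alkyne, in which the ortho acetate blocks premature heteroannulation and the two ester groups ease oxidative addition at the di-ortho-substituted C–I bond.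

Step 9
Reactants: 13 methyl 5-[2,4-bis(acetyloxy)-6-methylphenyl]pent-4-ynoate
Product: 14 methyl 5-(2,4-dihydroxy-6-methylphenyl)pent-4-ynoate
Conditions: K2CO3 (0.5 equiv), dry MeOH, 0 °C, argon; aq NH4Cl; used at once
Reagents that add atoms: none
Why: Zemplén-type transesterification removes aryl acetates rapidly, the methyl ester is degenerate toward methoxide, and the low temperature together with the electron-rich alkyne should keep the phenoxide from cyclising before the palladium step.

Step 10
Reactants: 14 methyl 5-(2,4-dihydroxy-6-methylphenyl)pent-4-ynoate; 7 1-iodo-3,5-dimethoxy-2,4-dimethylbenzene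
Product: 15 methyl 3-[3-(3,5-dimethoxy-2,4-dimethylphenyl)-6-hydroxy-4-methyl-1-benzofuran-2-yl]propanoate
Conditions: Pd(PPh3)4 (10 mol %), K2CO3 (3 equiv), 7 (1.5 equiv), degassed MeCN, 70 °C, slow addition of 14
Reagents that add atoms: none
Why: Oxidative addition of zerovalent palladium into the C–I bond of 7 gives an arylpalladium iodide (divalent palladium) that binds the triple bond of 14 as a π-acid. The ortho phenoxide then adds anti to the metal across the alkyne in a 5-endo-dig closure that forms O1–C2 and the furan ring, leaving a benzofuran-3-yl(aryl)palladium species whose reductive elimination forms C3–C1′ and returns zerovalent palladium. This is the Cacchi oxypalladation–reductive elimination of 2-alkynylphenols with aryl halides, a known route to 2,3-disubstituted benzofurans, and it brings the metal to the crowded C3 through the ring closure itself, not through transmetalation of a hindered nucleophile. No stereocentre is formed and the biaryl axis is left unassigned. Regiochemistry is fixed by geometry, since only the ortho oxygen can reach the alkyne and only at its distal carbon, so the para hydroxyl is a spectator (C–O coupling at a PPh3-ligated palladium centre is not competitive). The selectivity the step needs is arylative closure over plain cycloisomerisation to the 3-unsubstituted benzofuran, and it is favoured by the absence of copper, the mild carbonate base, the excess of 7 that keeps palladium as its aryl complex, and the slow addition of 14.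

Step 11
Reactants: 15 methyl 3-[3-(3,5-dimethoxy-2,4-dimethylphenyl)-6-hydroxy-4-methyl-1-benzofuran-2-yl]propanoate
Product: 16 3-[3-(3,5-dihydroxy-2,4-dimethylphenyl)-6-hydroxy-4-methyl-1-benzofuran-2-yl]propanoic acid
Conditions: BBr3 (8 equiv), CH2Cl2, −78 °C → rt; ice-water quench; crude carried on
Reagents that add atoms: none
Why: BBr3 ether cleavage removes both aryl methyl ethers, and excess reagent at room temperature is used deliberately to cleave the methyl ester as well (bromide attack on the O-methyl of the boron-complexed ester), so that one triol acid goes forward; any ester that survives is already the target and passes unchanged through step 12.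

Step 12
Reactants: 16 3-[3-(3,5-dihydroxy-2,4-dimethylphenyl)-6-hydroxy-4-methyl-1-benzofuran-2-yl]propanoic acid
Product: 17 talarominine A, methyl 3-[3-(3,5-dihydroxy-2,4-dimethylphenyl)-6-hydroxy-4-methyl-1-benzofuran-2-yl]propanoate
Conditions: MeOH, H2SO4 (cat.), 50 °C
Reagents that add atoms: methanol, CO
Why: Fischer esterification converts the carboxylic acid into the methyl ester by acid-catalysed addition–elimination in methanol, conditions under which phenols are not O-methylated.

**Compound list**

1 | 2,6-dimethoxytoluene | COc1cccc(OC)c1C | starting material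
2 | 2-(3,5-dimethoxy-4-methylphenyl)-4,4,5,5-tetramethyl-1,3,2-dioxaborolane | COc1cc(cc(OC)c1C)B1OC(C)(C)C(C)(C)O1 | intermediate
3 | 5-iodo-1,3-dimethoxy-2-methylbenzene | COc1cc(I)cc(OC)c1C | intermediate
4 | 2-[chloro(methoxy)methyl]-1-iodo-3,5-dimethoxy-4-methylbenzene (racemic; formed in the flask in step 3, not isolated) | COC(Cl)c1c(I)cc(OC)c(C)c1OC | intermediate
5 | 6-iodo-2,4-dimethoxy-3-methylbenzaldehyde | COc1cc(I)c(C=O)c(OC)c1C | intermediate
6 | (6-iodo-2,4-dimethoxy-3-methylphenyl)methanol (formed in the flask in step 4, not isolated) | COc1cc(I)c(CO)c(OC)c1C | intermediate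
7 | 1-iodo-3,5-dimethoxy-2,4-dimethylbenzene | COc1cc(I)c(C)c(OC)c1C | intermediate
8 | 3,5-dimethoxytoluene | COc1cc(C)cc(OC)c1 | starting material
9 | 2-iodo-1,5-dimethoxy-3-methylbenzene | COc1cc(C)c(I)c(OC)c1 | intermediate
10 | 4-iodo-5-methylbenzene-1,3-diol | Oc1cc(C)c(I)c(O)c1 | intermediate
11 | 4-iodo-5-methyl-1,3-phenylene diacetate | CC(=O)Oc1cc(C)c(I)c(OC(C)=O)c1 | intermediate
12 | methyl pent-4-ynoate | COC(=O)CCC#C | starting material
13 | methyl 5-[2,4-bis(acetyloxy)-6-methylphenyl]pent-4-ynoate | COC(=O)CCC#Cc1c(C)cc(OC(C)=O)cc1OC(C)=O | intermediate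
14 | methyl 5-(2,4-dihydroxy-6-methylphenyl)pent-4-ynoate | COC(=O)CCC#Cc1c(C)cc(O)cc1O | intermediate
15 | methyl 3-[3-(3,5-dimethoxy-2,4-dimethylphenyl)-6-hydroxy-4-methyl-1-benzofuran-2-yl]propanoate | COC(=O)CCc1oc2cc(O)cc(C)c2c1-c1cc(OC)c(C)c(OC)c1C | intermediate
16 | 3-[3-(3,5-dihydroxy-2,4-dimethylphenyl)-6-hydroxy-4-methyl-1-benzofuran-2-yl]propanoic acid | OC(=O)CCc1oc2cc(O)cc(C)c2c1-c1cc(O)c(C)c(O)c1C | intermediate
17 | talarominine A, methyl 3-[3-(3,5-dihydroxy-2,4-dimethylphenyl)-6-hydroxy-4-methyl-1-benzofuran-2-yl]propanoate | COC(=O)CCc1oc2cc(O)cc(C)c2c1-c1cc(O)c(C)c(O)c1C | target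

**Step count**

Total steps: 12. Longest linear sequence: 8 (steps 5–12, from 3,5-dimethoxytoluene); the aryl iodide branch is 4 steps (steps 1–4).

**Steps most likely to fail**

Step 10 (key step). The phenoxide may close onto the alkyne and the adduct be protonated before the hindered aryl group is delivered, so that cycloisomerisation without arylation takes over; reduction or homocoupling of the aryl iodide is a further risk. The fallback forms the ring and the biaryl bond in two separate known operations. It sets out from 9, 12 and 7. Sonogashira coupling of 9 with 12 (PdCl2(PPh3)2, CuI, Et3N) should give methyl 5-(2,4-dimethoxy-6-methylphenyl)pent-4-ynoate F1. Larock-type iodocyclisation (I2, CH2Cl2, rt; the ortho methoxy oxygen closes and loses its methyl group) should give methyl 3-(3-iodo-6-methoxy-4-methyl-1-benzofuran-2-yl)propanoate F2. Iodide 7 is converted by Miyaura borylation (PdCl2(dppf), B2pin2, KOAc, dioxane) into 2-(3,5-dimethoxy-2,4-dimethylphenyl)-4,4,5,5-tetramethyl-1,3,2-dioxaborolane F3. Suzuki–Miyaura coupling of F2 with F3 (Pd(OAc)2, SPhos, K3PO4, toluene/H2O, 100 °C) should give methyl 3-[3-(3,5-dimethoxy-2,4-dimethylphenyl)-6-methoxy-4-methyl-1-benzofuran-2-yl]propanoate F4. BBr3 under the conditions of step 11 then cleaves its three methyl ethers and the ester, and the route is rejoined at 16.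

Step 11. Ether cleavage may stop short, or the electron-rich benzofuran triol may degrade during the long exposure to BBr3 and HBr. The fallback moves the ether cleavage ahead of the key step, where neither the ester nor the benzofuran is present. It sets out from 7. BBr3 should give 5-iodo-2,4-dimethylbenzene-1,3-diol F5, the iodine being meta to both oxygens and so stable to acid. MOMCl with iPr2NEt should give 1-iodo-3,5-bis(methoxymethoxy)-2,4-dimethylbenzene F6. The arylative cyclisation of step 10 with 14 should then give methyl 3-{3-[3,5-bis(methoxymethoxy)-2,4-dimethylphenyl]-6-hydroxy-4-methyl-1-benzofuran-2-yl}propanoate F7. HCl in MeOH at 40 °C removes both acetals without touching the methyl ester and comes back to the route at target 17.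

Step 2. Protodeboronation, copper-mediated C–O coupling with the solvent (Chan–Lam type), or iodination of the activated ring positions by iodine formed under air may compete with ipso C–I bond formation. The fallback carries a bromide through the branch and exchanges the halogen at the end. It sets out from 2. CuBr2 (3 equiv) in MeOH/H2O at 80 °C should give 5-bromo-1,3-dimethoxy-2-methylbenzene F8. Rieche formylation as in step 3 should give 6-bromo-2,4-dimethoxy-3-methylbenzaldehyde F9. Et3SiH/TFA as in step 4 should give 1-bromo-3,5-dimethoxy-2,4-dimethylbenzene F10. Copper-catalysed aromatic Finkelstein exchange (CuI, NaI, trans-N,N′-dimethylcyclohexane-1,2-diamine, dioxane, 110 °C) then returns to the route at 7.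

**Further compounds**

F1 | step 10 | methyl 5-(2,4-dimethoxy-6-methylphenyl)pent-4-ynoate | COC(=O)CCC#Cc1c(C)cc(OC)cc1OC
F2 | step 10 | methyl 3-(3-iodo-6-methoxy-4-methyl-1-benzofuran-2-yl)propanoate | COC(=O)CCc1oc2cc(OC)cc(C)c2c1I
F3 | step 10 | 2-(3,5-dimethoxy-2,4-dimethylphenyl)-4,4,5,5-tetramethyl-1,3,2-dioxaborolane | COc1cc(B2OC(C)(C)C(C)(C)O2)c(C)c(OC)c1C
F4 | step 10 | methyl 3-[3-(3,5-dimethoxy-2,4-dimethylphenyl)-6-methoxy-4-methyl-1-benzofuran-2-yl]propanoate | COC(=O)CCc1oc2cc(OC)cc(C)c2c1-c1cc(OC)c(C)c(OC)c1C
F5 | step 11 | 5-iodo-2,4-dimethylbenzene-1,3-diol | Cc1c(O)cc(I)c(C)c1O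
F6 | step 11 | 1-iodo-3,5-bis(methoxymethoxy)-2,4-dimethylbenzene | COCOc1cc(I)c(C)c(OCOC)c1C
F7 | step 11 | methyl 3-{3-[3,5-bis(methoxymethoxy)-2,4-dimethylphenyl]-6-hydroxy-4-methyl-1-benzofuran-2-yl}propanoate | COC(=O)CCc1oc2cc(O)cc(C)c2c1-c1cc(OCOC)c(C)c(OCOC)c1C
F8 | step 2 | 5-bromo-1,3-dimethoxy-2-methylbenzene | COc1cc(Br)cc(OC)c1C
F9 | step 2 | 6-bromo-2,4-dimethoxy-3-methylbenzaldehyde | COc1cc(Br)c(C=O)c(OC)c1C
F10 | step 2 | 1-bromo-3,5-dimethoxy-2,4-dimethylbenzene | COc1cc(Br)c(C)c(OC)c1C
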